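**Retrosynthetic overview**

1. Disconnect C7=C8 (carotenoid numbering): Wittig union of C10 aldehyde 12 (ring plus formyl carbon C7) with C30 polyenyl phosphonium salt 20, then removal of one silyl group; 20 comes from crocetin dialdehyde and a geranyl ylide.
2. The cyclopentane (C2–C6) of 12 is not closed directly: it arises by six-to-five ring contraction of hydroxy mesylate 10, in which p-menthane C-1 shifts from C-2 to C-3 and C-2 leaves the ring as the formyl carbon.
3. Enabling feature: in the cyclohexane ring of 10, three adjacent carbons carry oxygen (quaternary C-1: CH3 and OSiEt3; C-2: OH; C-3: OMs) next to the isopropenyl-bearing C-4; with isopropenyl equatorial, the C3–OMs bond is equatorial and antiperiplanar to the C1–C2 ring bond, and the C-2 oxygen supplies the push.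
4. 10 is built from (S)-carvone: nucleophilic epoxidation fixes the tertiary C–O bond trans to isopropenyl, followed by hydride opening, oxidation, silylation, α′-hydroxylation, mesylation and ketone reduction.
5. Ring order: the target has one ring; it is formed in step 8 from the six-membered ring of carvone.

Key step: step 8

Remark: ring intermediates are discussed with p-menthane numbering (C-1 bears CH3, C-2 is the carvone carbonyl carbon, C-4 bears isopropenyl); the target uses carotenoid numbering.
Assumption: (S)-(+)-carvone, geranyl bromide and crocetin dialdehyde are taken as purchased; all polyene operations are run under argon with exclusion of light.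
Remark: the C-2 carbinol centres of 3, 4 and 10 are erased later; the epimer expected to predominate is drawn and the other would converge.

**Step 1**
Reactants: 1 (S)-(+)-carvone
Product: 2 (1S,4S,6S)-1-methyl-4-(prop-1-en-2-yl)-7-oxabicyclo[4.1.0]heptan-2-one (trans-carvone oxide)
Conditions: 30% aq. H2O2, NaOH (cat.), MeOH, 0 °C
Reagents that add atoms: hydrogen peroxide, OO
Why: Nucleophilic (Weitz–Scheffer) epoxidation of the enone: hydroperoxide adds axially to C-6 anti to the C-4 isopropenyl group, so the epoxide, and with it the future tertiary C–O bond, is set trans to isopropenyl, while the isolated 1,1-disubstituted alkene is inert to the nucleophilic oxidant.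

**Step 2**
Reactants: 2 trans-carvone oxide
Product: 4 (1S,2R,4S)-1-methyl-4-(prop-1-en-2-yl)cyclohexane-1,2-diol, via epoxy alcohol 3 (not isolated)
Conditions: LiAlH4, THF, 0 °C → rt; aq. NaOH work-up
Reagents that add atoms: none
Why: Hydride reduction: the ketone is reduced first (hydride anti to the epoxide oxygen, giving epoxy alkoxide 3), and the trisubstituted epoxide is then opened by SN2 attack of hydride at the secondary carbon C-6, which keeps the tertiary C-1–O bond and its configuration.

**Step 3**
Reactants: 4 diol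
Product: 5 (2S,5S)-2-hydroxy-2-methyl-5-(prop-1-en-2-yl)cyclohexan-1-one
Conditions: IBX, DMSO, rt
Reagents that add atoms: none
Why: IBX oxidation of the secondary hydroxyl of a secondary/tertiary 1,2-diol to the α-ketol without glycol cleavage; both C-2 epimers converge, and the tertiary alcohol and the alkene are untouched.

**Step 4**
Reactants: 5 α-ketol
Product: 6 (2S,5S)-2-methyl-5-(prop-1-en-2-yl)-2-[(triethylsilyl)oxy]cyclohexan-1-one
Conditions: Et3SiOTf, 2,6-lutidine, CH2Cl2, −78 → 0 °C
Reagents that add atoms: triethylsilyl trifluoromethanesulfonate, CC[Si](CC)(CC)OS(=O)(=O)C(F)(F)F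
Why: Silylation of the hindered tertiary hydroxyl with a silyl triflate; the ether later prevents retro-aldol and fragmentation pathways and leaves C-3 as the only enolisable position of the ketone.

**Step 5**
Reactants: 6 silyl ketol
Product: 8 (2S,5R,6R)-6-hydroxy-2-methyl-5-(prop-1-en-2-yl)-2-[(triethylsilyl)oxy]cyclohexan-1-one, via potassium enolate 7 (not isolated)
Conditions: KN(SiMe3)2, THF, −78 °C; then 2-(phenylsulfonyl)-3-phenyloxaziridine, −78 °C; aq. NH4Cl
Reagents that add atoms: 2-(phenylsulfonyl)-3-phenyloxaziridine, O=S(=O)(N1OC1c1ccccc1)c1ccccc1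
Why: Enolate hydroxylation with an N-sulfonyloxaziridine: the only possible enolate (C-2/C-3, since C-1 is quaternary) is oxidised on the face anti to the adjacent isopropenyl group, which places the new C-3 hydroxyl trans to isopropenyl (equatorial, also the more stable α-epimer).

**Step 6**
Reactants: 8 α′-hydroxy ketone
Product: 9 (1R,3S,6R)-3-methyl-2-oxo-6-(prop-1-en-2-yl)-3-[(triethylsilyl)oxy]cyclohexyl methanesulfonate
Conditions: MsCl, Et3N, CH2Cl2, −10 °C
Reagents that add atoms: methanesulfonyl chloride, CS(=O)(=O)Cl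
Why: O-Sulfonylation of the only free hydroxyl; the C-3 configuration is retained because only the O–H bond reacts.

**Step 7**
Reactants: 9 mesyloxy ketone
Product: 10 (1R,2S,3S,6R)-2-hydroxy-3-methyl-6-(prop-1-en-2-yl)-3-[(triethylsilyl)oxy]cyclohexyl methanesulfonate
Conditions: NaBH4, MeOH/THF, −20 → 0 °C
Reagents that add atoms: none
Why: Borohydride reduction of the ketone by axial attack anti to the axial C-1 methyl group should give mainly the equatorial C-2 alcohol; either C-2 epimer keeps the C3–OMs bond equatorial and antiperiplanar to the C1–C2 ring bond, so the outcome at this centre is not critical.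

**Step 8**
Reactants: 10 hydroxy mesylate
Product: 12 (1R,2S,5S)-2-methyl-5-(prop-1-en-2-yl)-2-[(triethylsilyl)oxy]cyclopentane-1-carbaldehyde, via diethylaluminium alkoxide 11 (not isolated)
Conditions: AlEt3 (3 equiv), CH2Cl2, −78 → 0 °C; aq. KNaC4H4O6 (potassium sodium tartrate) work-up
Reagents that add atoms: none
Why: AlEt3 converts the C-2 hydroxyl into diethylaluminium alkoxide 11 and activates the mesylate; the C1–C2 ring bond, antiperiplanar to the equatorial C3–OMs bond, then migrates from C-2 to C-3 with backside displacement of mesylate while C-2 becomes the formyl carbon, so the cyclohexane contracts to the cyclopentane. The closest known reaction types are the organoaluminium-promoted pinacol-type (semipinacol) rearrangement of 2-sulfonyloxy alcohols and the ring contraction of cyclohexane-1,2-diol monosulfonates to cyclopentanecarbaldehydes. The five-membered ring is closed by the 1,2-shift itself (new C1–C3 bond), not by an end-to-end cyclisation. The new stereocentre (the formyl-bearing carbon, former C-3) is set by inversion at the mesylate carbon, so the trans C-3/C-4 relationship from step 5 places CHO trans to isopropenyl and cis to the silyloxy group; the migrating quaternary C-1 keeps its configuration and C-4 is untouched. The step needs ring-bond migration rather than hydride shift, epoxide closure, elimination or ring cleavage: the equatorial isopropenyl anchor holds C–OMs equatorial so that only ring bonds are antiperiplanar to it, only the C1–C2 bond has the alkoxide push, and the silyl cap on the tertiary oxygen removes the free alkoxide needed for fragmentation or retro-aldol.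

**Step 9**
Reactants: 13 geranyl bromide
Product: 14 geranyltriphenylphosphonium bromide
Conditions: PPh3, toluene, rt
Reagents that add atoms: triphenylphosphine, c1ccc(cc1)P(c1ccccc1)c1ccccc1
Why: SN2 quaternisation of the primary allylic bromide by the phosphine at room temperature, which keeps the E geometry of the trisubstituted double bond.

**Step 10**
Reactants: 14 geranyltriphenylphosphonium bromide; 15 crocetin dialdehyde
Product: 18 apo-8'-lycopenal (all-E C30 aldehyde), via geranylidenephosphorane 16 (not isolated), via Z-olefin isomer 17 (not isolated)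
Conditions: NaN(SiMe3)2, THF, −78 °C; then 15 (3 equiv), THF/CH2Cl2, −78 → 0 °C; then heptane, reflux
Reagents that add atoms: none
Why: Wittig olefination with a semi-stabilised allylic ylide; the excess of the symmetrical dialdehyde limits double olefination, and the sterically hindered Z isomer at the new disubstituted double bond should equilibrate thermally to the all-E polyene, as is usual for carotenoid Wittig products.

**Step 11**
Reactants: 18 apo-8'-lycopenal
Product: 19 apo-8'-lycopenol (all-E C30 allylic alcohol)
Conditions: NaBH4, EtOH/CH2Cl2, 0 °C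
Reagents that add atoms: none
Why: 1,2-Reduction of the polyenal by borohydride, for which conjugate reduction does not compete.

**Step 12**
Reactants: 19 apo-8'-lycopenol
Product: 20 (all-E)-apo-8'-lycopenyltriphenylphosphonium bromide
Conditions: PPh3·HBr, MeOH/CH2Cl2, rt
Reagents that add atoms: triphenylphosphine hydrobromide, [Br-].c1ccc(cc1)[PH+](c1ccccc1)c1ccccc1
Why: Phosphonium salt formation from a polyene allylic alcohol through the delocalised allylic cation, which the phosphine captures at the terminal carbon, as in the standard preparation of retinyl and apo-carotenyl Wittig salts.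

**Step 13**
Reactants: 20 C30 phosphonium bromide; 12 cyclopentanecarbaldehyde
Product: 23 O-triethylsilyl ether of the target (all-E), via polyenylidenephosphorane 21 (not isolated), via 7Z-isomer 22 (not isolated)
Conditions: NaN(SiMe3)2, THF, −78 °C; then 12, −78 → 0 °C; then heptane, 80 °C
Reagents that add atoms: none
Why: Wittig olefination forming C7=C8: the pre-formed, weakly basic polyenyl ylide should add to the α-branched aldehyde at low temperature faster than it enolises it, so the C-6 stereocentre and the β-silyloxy group survive, and thermal equilibration of the hindered 7Z isomer gives the all-E chain.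

**Step 14**
Reactants: 23 silyl ether
Product: 24 CNP0222499.1 (target)
Conditions: Bu4NF, THF, 0 °C → rt
Reagents that add atoms: none
Why: Fluoride cleavage of the tertiary triethylsilyl ether under non-acidic conditions that the polyene tolerates; no stereocentre is affected.

**Compound list**

1 | (S)-(+)-carvone, (5S)-2-methyl-5-(prop-1-en-2-yl)cyclohex-2-en-1-one | CC1=CC[C@@H](CC1=O)C(C)=C | starting material
2 | trans-carvone oxide, (1S,4S,6S)-1-methyl-4-(prop-1-en-2-yl)-7-oxabicyclo[4.1.0]heptan-2-one (epoxide oxygen trans to isopropenyl) | C[C@]12O[C@H]1C[C@H](C(C)=C)CC2=O | intermediate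
3 | epoxy alcohol from 2 (2-OH cis to the epoxide oxygen; present as its aluminium alkoxide) | C[C@]12O[C@H]1C[C@H](C(C)=C)C[C@H]2O | intermediate (not isolated)
4 | (1S,2R,4S)-1-methyl-4-(prop-1-en-2-yl)cyclohexane-1,2-diol (tertiary OH trans to isopropenyl) | C[C@]1(O)CC[C@H](C(C)=C)C[C@H]1O | intermediate
5 | (2S,5S)-2-hydroxy-2-methyl-5-(prop-1-en-2-yl)cyclohexan-1-one | C[C@]1(O)CC[C@H](C(C)=C)CC1=O | intermediate
6 | (2S,5S)-2-methyl-5-(prop-1-en-2-yl)-2-[(triethylsilyl)oxy]cyclohexan-1-one | C[C@]1(O[Si](CC)(CC)CC)CC[C@H](C(C)=C)CC1=O | intermediate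
7 | potassium enolate of 6 | C[C@]1(O[Si](CC)(CC)CC)CC[C@H](C(C)=C)C=C1[O-].[K+] | intermediate (not isolated)
8 | (2S,5R,6R)-6-hydroxy-2-methyl-5-(prop-1-en-2-yl)-2-[(triethylsilyl)oxy]cyclohexan-1-one (6-OH trans to isopropenyl) | C[C@]1(O[Si](CC)(CC)CC)CC[C@H](C(C)=C)[C@@H](O)C1=O | intermediate
9 | (1R,3S,6R)-3-methyl-2-oxo-6-(prop-1-en-2-yl)-3-[(triethylsilyl)oxy]cyclohexyl methanesulfonate | C[C@]1(O[Si](CC)(CC)CC)CC[C@H](C(C)=C)[C@@H](OS(C)(=O)=O)C1=O | intermediate
10 | (1R,2S,3S,6R)-2-hydroxy-3-methyl-6-(prop-1-en-2-yl)-3-[(triethylsilyl)oxy]cyclohexyl methanesulfonate (OMs, OH, OSiEt3 and isopropenyl all equatorial) | C[C@]1(O[Si](CC)(CC)CC)CC[C@H](C(C)=C)[C@@H](OS(C)(=O)=O)[C@@H]1O | intermediate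
11 | diethylaluminium alkoxide of 10 | C[C@]1(O[Si](CC)(CC)CC)CC[C@H](C(C)=C)[C@@H](OS(C)(=O)=O)[C@@H]1O[Al](CC)CC | intermediate (not isolated)
12 | (1R,2S,5S)-2-methyl-5-(prop-1-en-2-yl)-2-[(triethylsilyl)oxy]cyclopentane-1-carbaldehyde (CHO cis to OSiEt3, trans to isopropenyl) | C=C(C)[C@H]1CC[C@](C)(O[Si](CC)(CC)CC)[C@@H]1C=O | intermediate
13 | geranyl bromide, (2E)-1-bromo-3,7-dimethylocta-2,6-diene | CC(C)=CCC/C(C)=C/CBr | starting material
14 | geranyltriphenylphosphonium bromide | [Br-].CC(C)=CCC/C(C)=C/C[P+](c1ccccc1)(c1ccccc1)c1ccccc1 | intermediate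
15 | crocetin dialdehyde, (2E,4E,6E,8E,10E,12E,14E)-2,6,11,15-tetramethylhexadeca-2,4,6,8,10,12,14-heptaenedial | O=C/C(C)=C/C=C/C(C)=C/C=C/C=C(C)/C=C/C=C(C)/C=O | starting material
16 | geranylidenetriphenylphosphorane | CC(C)=CCC/C(C)=C/C=P(c1ccccc1)(c1ccccc1)c1ccccc1 | intermediate (not isolated)
17 | (16Z)-isomer of 18 (new C16=C17 bond cis) | O=C/C(C)=C/C=C/C(C)=C/C=C/C=C(C)/C=C/C=C(C)/C=C\C=C(/C)CCC=C(C)C | intermediate (not isolated)
18 | apo-8'-lycopenal, (2E,4E,6E,8E,10E,12E,14E,16E,18E)-2,6,11,15,19,23-hexamethyltetracosa-2,4,6,8,10,12,14,16,18,22-decaenal | O=C/C(C)=C/C=C/C(C)=C/C=C/C=C(C)/C=C/C=C(C)/C=C/C=C(\C)CCC=C(C)C | intermediate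
19 | apo-8'-lycopenol, the all-E primary allylic alcohol of 18 | OC/C(C)=C/C=C/C(C)=C/C=C/C=C(C)/C=C/C=C(C)/C=C/C=C(\C)CCC=C(C)C | intermediate
20 | (all-E)-apo-8'-lycopenyltriphenylphosphonium bromide | [Br-].c1ccc(cc1)[P+](c1ccccc1)(c1ccccc1)C/C(C)=C/C=C/C(C)=C/C=C/C=C(C)/C=C/C=C(C)/C=C/C=C(\C)CCC=C(C)C | intermediate
21 | (all-E)-apo-8'-lycopenylidenetriphenylphosphorane | c1ccc(cc1)P(c1ccccc1)(c1ccccc1)=C/C(C)=C/C=C/C(C)=C/C=C/C=C(C)/C=C/C=C(C)/C=C/C=C(\C)CCC=C(C)C | intermediate (not isolated)
22 | (7Z)-isomer of 23 | C=C(C)[C@H]1CC[C@](C)(O[Si](CC)(CC)CC)[C@@H]1\C=C/C(C)=C/C=C/C(C)=C/C=C/C=C(C)/C=C/C=C(C)/C=C/C=C(\C)CCC=C(C)C | intermediate (not isolated)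
23 | O-triethylsilyl ether of the target (all-E) | C=C(C)[C@H]1CC[C@](C)(O[Si](CC)(CC)CC)[C@@H]1/C=C/C(C)=C/C=C/C(C)=C/C=C/C=C(C)/C=C/C=C(C)/C=C/C=C(\C)CCC=C(C)C | intermediate
24 | CNP0222499.1, (1S,2R,3S)-1-methyl-3-(prop-1-en-2-yl)-2-[(1E,3E,5E,7E,9E,11E,13E,15E,17E,19E)-3,7,12,16,20,24-hexamethylpentacosa-1,3,5,7,9,11,13,15,17,19,23-undecaen-1-yl]cyclopentan-1-ol | C=C(C)[C@H]1CC[C@](C)(O)[C@@H]1/C=C/C(C)=C/C=C/C(C)=C/C=C/C=C(C)/C=C/C=C(C)/C=C/C=C(\C)CCC=C(C)C | target

**Summary**

Total step count: 14. Longest linear sequence: 10 steps (steps 1–8, 13 and 14).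

**Steps most likely to fail, with fallbacks**

Step 8 (key step). What may go wrong: transfer of the silyl group from the tertiary oxygen to the neighbouring metal alkoxide followed by Grob-type cleavage of the ring, ethyl transfer from aluminium to the new aldehyde, or sluggish migration of the oxygen-bearing carbon. The fallback sets out from mesyloxy ketone 9 and triggers the same 1,2-shift at the ketone oxidation level by a quasi-Favorskii (semibenzilic) rearrangement. NaOMe in MeOH at 0 °C adds to the C-2 carbonyl, and the short-lived tetrahedral alkoxide expels the mesylate with migration of C-1 (same inversion at C-3). This gives methyl (1R,2S,5S)-2-methyl-5-(prop-1-en-2-yl)-2-[(triethylsilyl)oxy]cyclopentane-1-carboxylate F1. iBu2AlH (1 equiv, CH2Cl2, −78 °C) then reduces the ester to the aldehyde, and the route is rejoined at compound 12.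

Step 5. What may go wrong: poor facial selectivity in the enolate hydroxylation, or capture of the enolate by the sulfonimine by-product. An axial C-3 oxygen would later lead to hydride shift or elimination instead of ring contraction. The fallback sets out from ketone 6. LiN(SiMe3)2/Me3SiCl gives the trimethylsilyl enol ether of 6 F2. [Hydroxy(tosyloxy)iodo]benzene in CH2Cl2 then installs the sulfonate directly, giving (1R,3S,6R)-3-methyl-2-oxo-6-(prop-1-en-2-yl)-3-[(triethylsilyl)oxy]cyclohexyl 4-methylbenzenesulfonate F3. Its C-3 centre is epimerisable through the enol and can be equilibrated with Et3N to the equatorial, trans isomer. NaBH4 gives the corresponding 2-hydroxy tosylate F4, which undergoes the same AlEt3-promoted ring contraction and rejoins the route at compound 12.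

Step 13. What may go wrong: base-induced epimerisation at C-6 or β-elimination of the silyloxy group of the aldehyde by the ylide, and slow or incomplete Z-to-E equilibration of the new double bond. The fallback reverses the polarity of the union and sets out from aldehyde 12. NaBH4 gives [(1S,2S,5S)-2-methyl-5-(prop-1-en-2-yl)-2-[(triethylsilyl)oxy]cyclopentyl]methanol F5. Mitsunobu thioetherification with 1-phenyl-1H-tetrazole-5-thiol gives the 1-phenyltetrazol-5-yl sulfide F6. Oxidation with (NH4)6Mo7O24/H2O2 gives the 1-phenyltetrazol-5-yl sulfone F7. Julia–Kocienski olefination of F7 (KN(SiMe3)2, THF, −78 °C) with the non-enolisable C30 aldehyde 18 should form the C7=C8 bond with E selectivity and rejoins the route at compound 23.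

**Further compounds**

F1 | step 8 | methyl (1R,2S,5S)-2-methyl-5-(prop-1-en-2-yl)-2-[(triethylsilyl)oxy]cyclopentane-1-carboxylate | C=C(C)[C@H]1CC[C@](C)(O[Si](CC)(CC)CC)[C@@H]1C(=O)OC
F2 | step 5 | trimethylsilyl enol ether of 6 | C[C@]1(O[Si](CC)(CC)CC)CC[C@H](C(C)=C)C=C1O[Si](C)(C)C
F3 | step 5 | (1R,3S,6R)-3-methyl-2-oxo-6-(prop-1-en-2-yl)-3-[(triethylsilyl)oxy]cyclohexyl 4-methylbenzenesulfonate | C[C@]1(O[Si](CC)(CC)CC)CC[C@H](C(C)=C)[C@@H](OS(=O)(=O)c2ccc(C)cc2)C1=O
F4 | step 5 | (1R,2S,3S,6R)-2-hydroxy-3-methyl-6-(prop-1-en-2-yl)-3-[(triethylsilyl)oxy]cyclohexyl 4-methylbenzenesulfonate | C[C@]1(O[Si](CC)(CC)CC)CC[C@H](C(C)=C)[C@@H](OS(=O)(=O)c2ccc(C)cc2)[C@@H]1O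
F5 | step 13 | [(1S,2S,5S)-2-methyl-5-(prop-1-en-2-yl)-2-[(triethylsilyl)oxy]cyclopentyl]methanol | C=C(C)[C@H]1CC[C@](C)(O[Si](CC)(CC)CC)[C@@H]1CO
F6 | step 13 | 1-phenyl-1H-tetrazol-5-yl sulfide of F5 | C=C(C)[C@H]1CC[C@](C)(O[Si](CC)(CC)CC)[C@@H]1CSc1nnnn1-c1ccccc1
F7 | step 13 | 1-phenyl-1H-tetrazol-5-yl sulfone of F5 | C=C(C)[C@H]1CC[C@](C)(O[Si](CC)(CC)CC)[C@@H]1CS(=O)(=O)c1nnnn1-c1ccccc1
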